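30 s after the start south-east is chilled, so I ask whether its fast start is over by then.

| flask | substrate | partner | temperature | remark | time |
|---|---|---|---|---|---|
| alder | 0.10 M | 1.2 equiv | 25 °C | run made earlier |  |
| ash | 0.10 M | 1.7 equiv | 36 °C | run made earlier |  |
| south | 0.10 M | 1.30 equiv |  | at 40 °C throughout | 2.5 min |
| south-east | 0.10 M | 2.00 equiv |  | at 40 °C until 30 s, from then on at 20 °C | 2.5 min |

| run | time / min | target / % |
|---|---|---|
| alder | 1.00 | 8 |
| alder | 2.00 | 16 |
| alder | 3.00 | 15 |
| alder | 4.00 | 16 |
| alder | 5.00 | 22 |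
| ash | 0.200 | 5 |
| ash | 0.417 | 10 |
| ash | 0.667 | 14 |
| ash | 1.33 | 16 |
| ash | 2.50 | 21 |

(readings scatter by 2 percentage points)

- which of the two ends with the higher amount of target, in percent of the substrate charged ("neither" if they lie within 2 percentage points) (south / south-east / neither)
- target at the end, in percent of the substrate charged, south
- target at the end, in percent of the substrate charged, south-east



The readings of both runs rise to a plateau near 15.0% and then climb slowly. In the ash run the plateau over the rate up to the first reading gives 0.600 min, the burst time, and in the alder run 1.88 min. With rates taken proportional to [partner], the ratio of ash to alder is 2.21 for the burst and, from the late slopes, 1.51 for the climb. Scaling in temperature, I reckon a burst time of 0.588 min for south and 0.382 min for south-east, which is shorter than the time to the switch. Adding the climb after the burst in south, and after the switch in south-east, I get 22.3% and 20.5%. That gap of 1.8 percentage points is smaller than the margin, so I say neither.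

The forecast gives 23% for south and 19.5% for south-east, and picks south: “South is likely higher, but the margin is modest.”

The flasks give 19.2% in south and 19.9% in south-east: neither.

    substrate ⇌ intermediate A (K = 2.60, k = 0.0530 s⁻¹, Ea = 83.0 kJ mol⁻¹, ΔH = −27.0 kJ mol⁻¹)
    intermediate A ⇌ intermediate B (K = 1.10, k = 0.00480 s⁻¹, Ea = 80.0 kJ mol⁻¹, ΔH = −24.0 kJ mol⁻¹)
    substrate + partner ⇌ intermediate C (K = 7.30 L mol⁻¹, k = 0.240 L mol⁻¹ s⁻¹, Ea = 39.0 kJ mol⁻¹, ΔH = −26.0 kJ mol⁻¹)
    intermediate C → intermediate D (k = 0.120 s⁻¹, Ea = 88.0 kJ mol⁻¹)
    partner + intermediate D → side product (k = 0.590 L mol⁻¹ s⁻¹, Ea = 61.0 kJ mol⁻¹)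
    partner + intermediate D → target (k = 2.70 L mol⁻¹ s⁻¹, Ea = 52.0 kJ mol⁻¹)
    target ⇌ isomer of the product (K = 0.120, k = 0.0310 s⁻¹, Ea = 91.0 kJ mol⁻¹, ΔH = 8.00 kJ mol⁻¹)
    2 substrate → homo dimer (k = 0.710 L mol⁻¹ s⁻¹, Ea = 63.0 kJ mol⁻¹)
    (constants at 40 °C)

At the switch, past its reckoned burst time of 0.382 min, south-east holds 15.8% target, and it adds 4.1 points in the cold. South ends 3 points below my figure. The neighbour is south read at 1.0 min, which is 1.70 burst times. The same line gives 16.6% there, and that flask holds 14.3%.

The readings are simulated with constants of no real substance; the scatter is artificial.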